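(The data are simulated for an exercise; the scatter is artificial.)

Two questions stand below, and I answer both with one quantity: the part of the charge that sits in chains at the end.

| flask | free monomer | protic impurity | initiator | remark | time |
|---|---|---|---|---|---|
| dusk | 0.72 M | 0.45 M | 3 mM | run made earlier |  |
| summer | 1.8 M | 0.45 M | 3 mM | run made earlier |  |
| larch | 0.60 M | 0.450 M | 3.0 mM |  | 10 min |
| ash | 1.0 M | 0.450 M | 3.0 mM |  | 10 min |
| birch | 1.5 M | 0.450 M | 3.0 mM |  | 10 min |

- dusk (time / min: monomer in chains / %, free monomer / %): 0.417: 7.4, 89.3; 0.833: 13.9, 82.2; 1.33: 20.9, 73.1; 2.50: 34.3, 57.2; 5.00: 48.0, 35.1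
- summer (time / min: monomer in chains / %, free monomer / %): 0.417: 7.3, 89.9; 1.33: 21.5, 71.6; 2.50: 32.7, 57.3; 4.00: 43.5, 43.1; 5.00: 48.7, 37.6

(scatter of a reading: 1 percentage point)

* [monomer in chains] at the end for larch, ash, birch, in this order
* how the row runs (rises all the way / hardly changes / falls all the way / rises, then falls / falls, then rises)

- candidate steps: initiator -> 2 initiating radical; free monomer + initiating radical -> growing radical + monomer in chains; free monomer + growing radical -> monomer in chains + growing radical; 2 growing radical -> dead chain; protic impurity + free monomer -> quenched substrate
- "hardly changes" means that all values lie within two and a half points (for a concentration: within two and a half percent of the largest)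

The summer charge is 2.50 times the dusk charge, yet at 5.00 min you read 48.7% of the charge in chains for summer and 48.0% for dusk, which differ by less than the scatter of 1 percentage point. So I draw one curve for both runs, in parts of the charge.

The curve starts at 0.176 min⁻¹, the mean speed up to the first readings. Between 2.50 min and 5.00 min the two runs average 0.0594 min⁻¹, less than at the start. Taking the fade as exponential between the middles of those two stretches gives a fade rate of 0.307 min⁻¹, so on these readings the speed halves every 2.26 min; that is the knee.

At 5.00 min the mean of the two runs stands at 48.4%. The fading speed adds 10.3% by 10 min, which gives 58.7%. This is the end share, the part of the charge in chains at the asked time. Continued without end, the same fade levels off near 61.5%.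

Multiplying the end share by each charge, I expect 0.352 M, 0.587 M and 0.880 M. The forecast gave 0.36 M, 0.62 M and 0.94 M, rises all the way, on the ground that “the rate per unit of monomer is the same”. My birch figure lies below the forecast's.

The flask gives 0.360 M, 0.604 M and 0.914 M: the row rises all the way.

    initiator → 2 initiating radical (k = 0.00420 s⁻¹)
    free monomer + initiating radical → growing radical + monomer in chains (k = 21000 L mol⁻¹ s⁻¹)
    free monomer + growing radical → monomer in chains + growing radical, rate k3*[growing radical]*[free monomer] (k = 3700 L mol⁻¹ s⁻¹)
    2 growing radical → dead chain (k = 1.50 × 10⁷ L mol⁻¹ s⁻¹)
    protic impurity + free monomer → quenched substrate (k = 0.00200 L mol⁻¹ s⁻¹)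

The end share falls a little short in larch, at 0.352 M against 0.360 M, and in birch, at 0.880 M against 0.914 M. The largest single effect on the end figure in birch is growing radicals meeting in pairs as dead chain: with that step taken away, birch reaches 1.49 M instead of 0.914 M.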